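## Retrosynthetic overview

1. Locants: lactone ring O1–C2(=O)–C3=C4–C5H2–C6H2–C7(CH3); side chain C1′(OAc)–C2′=C3′(CH3)–C4′–C5′–C6′(OH), with C6′ bonded to C7.
2. The only ring (the oxepinone) is formed last, by intramolecular Horner–Wadsworth–Emmons olefination (C3=C4); C4 comes from CO by hydroformylation of a C5=C6 vinyl group on C7.
3. Key disconnection C6′–C7: aldehyde 3 (C1′–C6′, two steps from geranyl acetate) plus allylboronate 11, generated in the same flask from dienyl ester 9 and pinacolborane (three components, both stereocentres set).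
4. Enabling feature: C7 is a fully substituted carbon that carries the ring oxygen O1 and a methyl group and is followed by the ring methylenes C6 and C5. It is therefore the γ-carbon of an (E)-γ-acyloxy-γ-methylallylboronate whose O-acyl bond already is the O1–C2 ester of the ring and whose transposed vinyl group is C6=C5.
5. Dienyl ester 9 is made from alkylated phosphonoacetic acid 6 by esterification with buta-2,3-dien-1-ol and a gold-catalysed 1,3-acyloxy shift.

Key step: step 6

Remarks on the chemistry (assumptions): commercial geranyl acetate is taken as the pure 2E isomer and buta-2,3-dien-1-ol as purchasable. The phosphonate-bearing carbon is carried as a mixture of epimers because it becomes sp2 in step 9.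

## Route

Step 1
Reactants: 1 geranyl acetate
Product: 2 (2E)-5-(3,3-dimethyloxiran-2-yl)-3-methylpent-2-en-1-yl acetate (racemic)
Conditions: mCPBA (1.05 equiv), NaHCO3, CH2Cl2, 0 °C
Reagents that add atoms: mCPBA, OOC(=O)c1cccc(Cl)c1
Why: Prilezhaev epoxidation should be site-selective for the electron-rich 6,7-alkene because the 2,3-alkene is deactivated by the allylic acetate; the epoxide stereocentre is destroyed in step 2.

Step 2
Reactants: 2 (2E)-5-(3,3-dimethyloxiran-2-yl)-3-methylpent-2-en-1-yl acetate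
Product: 3 (2E)-3-methyl-6-oxohex-2-en-1-yl acetate
Conditions: H5IO6 (1.2 equiv), THF/H2O, 0 °C → rt
Reagents that add atoms: none
Why: Periodic acid hydrates the epoxide and cleaves the resulting glycol in one pot (Malaprade-type cleavage), excising acetone while the allylic acetate and the 2E alkene are left untouched.

Step 3
Reactants: 4 (diethoxyphosphoryl)acetic acid; 5 5-bromo-2-methylpent-2-ene
Product: 6 2-(diethoxyphosphoryl)-6-methylhept-5-enoic acid (racemic)
Conditions: n-BuLi (2.1 equiv), THF, −60 °C; then 5, DMPU, −60 °C → rt; aq. HCl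
Reagents that add atoms: none
Why: The carboxylate/α-phosphonyl dianion should be alkylated at carbon by the primary bromide (SN2 alkylation of a phosphonoacetic acid dianion); the new stereocentre is racemic and is erased in step 9.

Step 4
Reactants: 6 2-(diethoxyphosphoryl)-6-methylhept-5-enoic acid; 7 buta-2,3-dien-1-ol
Product: 8 buta-2,3-dien-1-yl 2-(diethoxyphosphoryl)-6-methylhept-5-enoate
Conditions: EDC·HCl, DMAP (cat.), CH2Cl2, 0 °C → rt
Reagents that add atoms: none
Why: Steglich-type carbodiimide esterification of an unhindered primary alcohol with an activated α-phosphono acid should proceed under neutral conditions that do not touch the allene.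

Step 5
Reactants: 8 buta-2,3-dien-1-yl 2-(diethoxyphosphoryl)-6-methylhept-5-enoate
Product: 9 buta-1,3-dien-2-yl 2-(diethoxyphosphoryl)-6-methylhept-5-enoate
Conditions: Ph3PAuNTf2 (1 mol%), CH2Cl2, rt
Reagents that add atoms: none
Why: Cationic gold(I) activates the allene and the ester carbonyl oxygen attacks its central carbon, a 1,3-acyloxy shift known for allenylcarbinol esters that gives the 1,3-dien-2-yl ester without enolate chemistry.

Step 6
Reactants: 3 (2E)-3-methyl-6-oxohex-2-en-1-yl acetate; 9 buta-1,3-dien-2-yl 2-(diethoxyphosphoryl)-6-methylhept-5-enoate; 10 pinacolborane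
Product: 13 (3S,4R,7E)-9-acetoxy-4-hydroxy-3,7-dimethylnona-1,7-dien-3-yl 2-(diethoxyphosphoryl)-6-methylhept-5-enoate, via allylboronate 11 (not isolated), via borate ester 12 (not isolated)
Conditions: 9 (1.1 equiv), 10 (1.0 equiv), Ni(cod)2/PCy3 (2.5 mol%), toluene, 0 °C → rt; dry air, 10 min; then 3, (S)-TRIP (10 mol%), 4 Å MS, −30 °C → rt; aq. NaHCO3
Reagents that add atoms: none
Why: Proposed new method: Ni(0) inserts into H–Bpin and should deliver hydride to the CH2 terminus next to the acyloxy-bearing carbon of the s-cis diene and boron to the other terminus, so that 11 forms with methyl cis and acyloxy trans to CH2B; 11 then adds through its γ-carbon to the aldehyde in a closed chair (Zimmerman–Traxler) transition state activated by hydrogen bonding of the chiral phosphoric acid to a boronate oxygen, giving borate 12, which is hydrolysed on work-up. The closest known reaction types are the Ni- and Fe-catalysed 1,4-hydroboration of 2-alkyl-1,3-dienes with one-pot aldehyde allylation and the phosphoric acid-catalysed allylboration of aldehydes with γ,γ-disubstituted and with γ-silyloxy allyl pinacolboronates; new are the 2-acyloxy diene and the use of its acyl group as the future lactone acyl. No ring is closed in this step. C7 is set by the enol-ester geometry of 11 (the E-positioned acyloxy group ends anti and the Z-positioned methyl syn to the new hydroxyl) and C6′ by the catalyst ((S)-TRIP is expected to direct attack to the Si face, the mirror image of the Re-face attack established for (R)-TRIP), which together should give 6′R,7S. The step needs 1,4- instead of 1,2-hydroboration with hydride at the substituted terminus, γ-attack before any E/Z scrambling, and no acyl migration; the first is the normal course for 2-substituted dienes, the second follows from the six-membered transition state and the configurational stability of pinacol allylboronates, and the third from keeping the product as its borate until a neutral work-up. Ni(0) and PCy3 are oxidised by air before 3 is added so that neither the allylic acetate nor the acid catalyst is consumed.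

Step 7
Reactants: 13 (3S,4R,7E)-9-acetoxy-4-hydroxy-3,7-dimethylnona-1,7-dien-3-yl 2-(diethoxyphosphoryl)-6-methylhept-5-enoate
Product: 14 (3S,4R,7E)-9-acetoxy-3,7-dimethyl-4-(triethylsilyloxy)nona-1,7-dien-3-yl 2-(diethoxyphosphoryl)-6-methylhept-5-enoate
Conditions: TESOTf, 2,6-lutidine, CH2Cl2, −78 °C
Reagents that add atoms: triethylsilyl triflate, CC[Si](CC)(CC)OS(=O)(=O)C(F)(F)F
Why: Low-temperature silylation of the secondary alcohol with a non-nucleophilic base should block 1,2-acyl migration from the tertiary to the secondary oxygen and lactol formation in the next two steps.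

Step 8
Reactants: 14 (3S,4R,7E)-9-acetoxy-3,7-dimethyl-4-(triethylsilyloxy)nona-1,7-dien-3-yl 2-(diethoxyphosphoryl)-6-methylhept-5-enoate
Product: 15 (4S,5R,8E)-10-acetoxy-4,8-dimethyl-1-oxo-5-(triethylsilyloxy)dec-8-en-4-yl 2-(diethoxyphosphoryl)-6-methylhept-5-enoate
Conditions: Rh(acac)(CO)2 (1 mol%), BiPhePhos (3 mol%), CO/H2 (1:1, 10 bar), toluene, 60 °C
Reagents that add atoms: carbon monoxide, [C-]#[O+]
Why: Rhodium/bisphosphite hydroformylation should react only at the single monosubstituted alkene and, at a vinyl group on a quaternary carbon, give the linear aldehyde, while the trisubstituted alkenes stay inert.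

Step 9
Reactants: 15 (4S,5R,8E)-10-acetoxy-4,8-dimethyl-1-oxo-5-(triethylsilyloxy)dec-8-en-4-yl 2-(diethoxyphosphoryl)-6-methylhept-5-enoate
Product: 16 (2E,6R)-3-methyl-6-[(2S)-2-methyl-6-(4-methylpent-3-en-1-yl)-7-oxo-2,3,4,7-tetrahydrooxepin-2-yl]-6-(triethylsilyloxy)hex-2-en-1-yl acetate
Conditions: LiCl, DBU, MeCN, rt, 1 mM (slow addition)
Reagents that add atoms: none
Why: Intramolecular Horner–Wadsworth–Emmons olefination under mild LiCl/amine conditions at high dilution should close the seven-membered ring, which itself enforces the cis relationship of C5 and C2 across C3=C4 and removes the phosphonate-carbon stereocentre.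

Step 10
Reactants: 16 (2E,6R)-3-methyl-6-[(2S)-2-methyl-6-(4-methylpent-3-en-1-yl)-7-oxo-2,3,4,7-tetrahydrooxepin-2-yl]-6-(triethylsilyloxy)hex-2-en-1-yl acetate
Product: 17 (2E,6R)-6-hydroxy-3-methyl-6-[(2S)-2-methyl-6-(4-methylpent-3-en-1-yl)-7-oxo-2,3,4,7-tetrahydrooxepin-2-yl]hex-2-en-1-yl acetate
Conditions: HF·pyridine, pyridine, THF, 0 °C → rt
Reagents that add atoms: none
Why: Buffered fluoride desilylation should cleave only the triethylsilyl ether and leave the allylic acetate, the lactone and both stereocentres untouched.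

## Compound list

1 | geranyl acetate, (2E)-3,7-dimethylocta-2,6-dien-1-yl acetate | CC(=O)OC/C=C(\C)CCC=C(C)C | starting material
2 | (2E)-5-(3,3-dimethyloxiran-2-yl)-3-methylpent-2-en-1-yl acetate (racemic) | CC(=O)OC/C=C(\C)CCC1OC1(C)C | intermediate
3 | (2E)-3-methyl-6-oxohex-2-en-1-yl acetate | CC(=O)OC/C=C(\C)CCC=O | intermediate
4 | (diethoxyphosphoryl)acetic acid | OC(=O)CP(=O)(OCC)OCC | starting material
5 | 5-bromo-2-methylpent-2-ene | CC(C)=CCCBr | starting material
6 | 2-(diethoxyphosphoryl)-6-methylhept-5-enoic acid (racemic) | CC(C)=CCCC(C(=O)O)P(=O)(OCC)OCC | intermediate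
7 | buta-2,3-dien-1-ol | C=C=CCO | starting material
8 | buta-2,3-dien-1-yl 2-(diethoxyphosphoryl)-6-methylhept-5-enoate | C=C=CCOC(=O)C(CCC=C(C)C)P(=O)(OCC)OCC | intermediate
9 | buta-1,3-dien-2-yl 2-(diethoxyphosphoryl)-6-methylhept-5-enoate | C=CC(=C)OC(=O)C(CCC=C(C)C)P(=O)(OCC)OCC | intermediate
10 | pinacolborane (4,4,5,5-tetramethyl-1,3,2-dioxaborolane) | [H]B1OC(C)(C)C(C)(C)O1 | starting material
11 | (2E)-4-(4,4,5,5-tetramethyl-1,3,2-dioxaborolan-2-yl)but-2-en-2-yl 2-(diethoxyphosphoryl)-6-methylhept-5-enoate (methyl cis to CH2B) | C/C(=C\CB1OC(C)(C)C(C)(C)O1)OC(=O)C(CCC=C(C)C)P(=O)(OCC)OCC | intermediate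
12 | (3S,4R,7E)-9-acetoxy-3,7-dimethyl-4-[(4,4,5,5-tetramethyl-1,3,2-dioxaborolan-2-yl)oxy]nona-1,7-dien-3-yl 2-(diethoxyphosphoryl)-6-methylhept-5-enoate | CC(=O)OC/C=C(\C)CC[C@@H](OB1OC(C)(C)C(C)(C)O1)[C@](C)(C=C)OC(=O)C(CCC=C(C)C)P(=O)(OCC)OCC | intermediate
13 | (3S,4R,7E)-9-acetoxy-4-hydroxy-3,7-dimethylnona-1,7-dien-3-yl 2-(diethoxyphosphoryl)-6-methylhept-5-enoate | CC(=O)OC/C=C(\C)CC[C@@H](O)[C@](C)(C=C)OC(=O)C(CCC=C(C)C)P(=O)(OCC)OCC | intermediate
14 | (3S,4R,7E)-9-acetoxy-3,7-dimethyl-4-(triethylsilyloxy)nona-1,7-dien-3-yl 2-(diethoxyphosphoryl)-6-methylhept-5-enoate | CC(=O)OC/C=C(\C)CC[C@@H](O[Si](CC)(CC)CC)[C@](C)(C=C)OC(=O)C(CCC=C(C)C)P(=O)(OCC)OCC | intermediate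
15 | (4S,5R,8E)-10-acetoxy-4,8-dimethyl-1-oxo-5-(triethylsilyloxy)dec-8-en-4-yl 2-(diethoxyphosphoryl)-6-methylhept-5-enoate | CC(=O)OC/C=C(\C)CC[C@@H](O[Si](CC)(CC)CC)[C@](C)(CCC=O)OC(=O)C(CCC=C(C)C)P(=O)(OCC)OCC | intermediate
16 | (2E,6R)-3-methyl-6-[(2S)-2-methyl-6-(4-methylpent-3-en-1-yl)-7-oxo-2,3,4,7-tetrahydrooxepin-2-yl]-6-(triethylsilyloxy)hex-2-en-1-yl acetate | CC(=O)OC/C=C(\C)CC[C@@H](O[Si](CC)(CC)CC)[C@]1(C)CCC=C(CCC=C(C)C)C(=O)O1 | intermediate
17 | (2E,6R)-6-hydroxy-3-methyl-6-[(2S)-2-methyl-6-(4-methylpent-3-en-1-yl)-7-oxo-2,3,4,7-tetrahydrooxepin-2-yl]hex-2-en-1-yl acetate | CC(=O)OC/C=C(\C)CC[C@@H](O)[C@]1(C)CCC=C(CCC=C(C)C)C(=O)O1 | target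

## Step count and risks

Total steps: 10. Longest linear sequence: 8 steps (4 and 5 to 17, steps 3–10).

Steps most likely to fail:

1. Step 6 (Proposed new method). Hydride may go to the wrong diene terminus or boron may add 1,2. The electron-poor enol-ester allylboronate may also transfer too slowly for the catalyst to control the aldehyde face, and acyl migration to the new secondary oxygen may set in. The fallback uses known chemistry, sets out from aldehyde 3 (with acid 6) and comes back at 14. The lithium enolate (LDA, THF, −78 °C) of (2S,5S)-2-tert-butyl-5-methyl-1,3-dioxolan-4-one F1, the pivalaldehyde acetal of (S)-lactic acid, is added to 3. Attack anti to the tert-butyl group (self-regeneration of the lactic acid stereocentre) fixes C7, and the C6′ epimers are separated to give the aldol adduct F2. TESOTf/2,6-lutidine gives the silyl ether F3. Excess DIBAL-H at −78 °C reduces the lactone carbonyl and also cleaves the acetate, giving the lactol F4. Ph3P=CH2 opens the lactol, which loses its acetal carbon, to the vinyl diol (2E,6R,7S)-3,7-dimethyl-6-(triethylsilyloxy)nona-2,8-diene-1,7-diol F5. Ac2O/pyridine acetylates only the primary hydroxyl, giving the tertiary alcohol (2E,6R,7S)-7-hydroxy-3,7-dimethyl-6-(triethylsilyloxy)nona-2,8-dien-1-yl acetate F6. DCC/DMAP esterification with 6, which reacts through its phosphonoketene and so acylates tertiary alcohols, gives 14.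

2. Step 9. Intermolecular olefination (cyclo-oligomerisation) may outrun closure of the seven-membered ring. The fallback sets out from 15 and comes back at 16 by ring-closing metathesis. Wittig methylenation of the aldehyde (Ph3P=CH2, THF, −78 °C) gives the terminal alkene (5S,6R,9E)-11-acetoxy-5,9-dimethyl-6-(triethylsilyloxy)undeca-1,9-dien-5-yl 2-(diethoxyphosphoryl)-6-methylhept-5-enoate F7. Horner–Wadsworth–Emmons reaction of its phosphonate with formaldehyde (aq. HCHO, K2CO3) gives the α-methylene ester (5S,6R,9E)-11-acetoxy-5,9-dimethyl-6-(triethylsilyloxy)undeca-1,9-dien-5-yl 6-methyl-2-methylidenehept-5-enoate F8. Ring-closing metathesis (second-generation Hoveyda–Grubbs catalyst, toluene, 80 °C, high dilution) then forms C3=C4 and gives 16.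

3. Step 8. Hydroformylation next to the quaternary carbon may be slow, so that alkene isomerisation or hydrogenation, or ionisation of the allylic acetate, competes. The fallback sets out from 14 and comes back at 15 by stoichiometric hydroboration–carbonylation. 9-BBN (THF, rt) hydroborates only the vinyl group to give the trialkylborane (3S,4R,7E)-9-acetoxy-1-(9-borabicyclo[3.3.1]nonan-9-yl)-3,7-dimethyl-4-(triethylsilyloxy)non-7-en-3-yl 2-(diethoxyphosphoryl)-6-methylhept-5-enoate F9. Carbonylation (CO, 1 atm) in the presence of potassium triisopropoxyborohydride, followed by buffered H2O2 (pH 7), gives aldehyde 15.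

Further compounds
F1 | step 6 | (2S,5S)-2-tert-butyl-5-methyl-1,3-dioxolan-4-one | C[C@@H]1O[C@H](C(C)(C)C)OC1=O
F2 | step 6 | aldol adduct, (2E,6R)-6-[(2S,4R)-2-tert-butyl-4-methyl-5-oxo-1,3-dioxolan-4-yl]-6-hydroxy-3-methylhex-2-en-1-yl acetate | CC(=O)OC/C=C(\C)CC[C@@H](O)[C@@]1(C)O[C@H](C(C)(C)C)OC1=O
F3 | step 6 | triethylsilyl ether of F2 | CC(=O)OC/C=C(\C)CC[C@@H](O[Si](CC)(CC)CC)[C@@]1(C)O[C@H](C(C)(C)C)OC1=O
F4 | step 6 | lactol from F3 (dioxolanone C=O reduced to CH–OH, acetate cleaved to the primary alcohol; lactol carbon as a mixture) | OC/C=C(\C)CC[C@@H](O[Si](CC)(CC)CC)[C@@]1(C)O[C@H](C(C)(C)C)OC1O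
F5 | step 6 | (2E,6R,7S)-3,7-dimethyl-6-(triethylsilyloxy)nona-2,8-diene-1,7-diol | OC/C=C(\C)CC[C@@H](O[Si](CC)(CC)CC)[C@@](C)(O)C=C
F6 | step 6 | (2E,6R,7S)-7-hydroxy-3,7-dimethyl-6-(triethylsilyloxy)nona-2,8-dien-1-yl acetate | CC(=O)OC/C=C(\C)CC[C@@H](O[Si](CC)(CC)CC)[C@@](C)(O)C=C
F7 | step 9 | (5S,6R,9E)-11-acetoxy-5,9-dimethyl-6-(triethylsilyloxy)undeca-1,9-dien-5-yl 2-(diethoxyphosphoryl)-6-methylhept-5-enoate | CC(=O)OC/C=C(\C)CC[C@@H](O[Si](CC)(CC)CC)[C@](C)(CCC=C)OC(=O)C(CCC=C(C)C)P(=O)(OCC)OCC
F8 | step 9 | (5S,6R,9E)-11-acetoxy-5,9-dimethyl-6-(triethylsilyloxy)undeca-1,9-dien-5-yl 6-methyl-2-methylidenehept-5-enoate | CC(=O)OC/C=C(\C)CC[C@@H](O[Si](CC)(CC)CC)[C@](C)(CCC=C)OC(=O)C(=C)CCC=C(C)C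
F9 | step 8 | (3S,4R,7E)-9-acetoxy-1-(9-borabicyclo[3.3.1]nonan-9-yl)-3,7-dimethyl-4-(triethylsilyloxy)non-7-en-3-yl 2-(diethoxyphosphoryl)-6-methylhept-5-enoate | CC(=O)OC/C=C(\C)CC[C@@H](O[Si](CC)(CC)CC)[C@](C)(CCB1C2CCCC1CCC2)OC(=O)C(CCC=C(C)C)P(=O)(OCC)OCC
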